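**Plan**
1. Cuts (eremophilane numbering: decalin C-1 to C-10, C-14 methyl on C-5, C-15 methyl on C-4, C-11 to C-13 on C-7): the C-3 ester C–O bond, the C-7–C-11 bond, then C-6–C-7 and C-5–C-10 together, which opens rings A and B to one chain; the chain is cut at C-9–C-10 (aldol) and C-3–C-4 (crotylboration).
2. Enabling feature: ring A carries oxygen on C-7 and C-8 next to C-9=C-10, so C-7, C-8, C-9, C-10 are the four carbons of a 2,3-dioxygenated furan (the silyl enol ether of a 3-methoxybutenolide); C-5=C-6 is a 1,1-disubstituted alkene held on C-10 by the cis-alkenyl chain C-1 to C-4, which becomes ring B.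
3. Forward: allylboronate plus ynal sets C-3/C-4; formylation, pyruvate aldol, O-methylation and semi-hydrogenation give the butenolide; the dearomatizing intramolecular furan Diels–Alder reaction then closes ring B and ring A together and leaves a C-7 ketone, a C-8 enol ether and a C-10 hydroxyl.
4. Endgame: alkenyl-metal addition at C-7, acetylation, acid collapse to the 1,9-dien-8-one, and esterification with the separately made dienoic acid.
5. Stereochemistry: C-3/C-4 from a catalytic asymmetric syn-crotylboration; C-5 from the key step under control of C-3/C-4; C-7 from addition anti to the axial C-14 methyl; C-6′ of the side chain from (R)-2-methylbutan-1-ol.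
6. Helpers: the trimethylsilyl group, the furan oxygen (as C-10 hydroxyl) and the C-8 methyl ether are all gone after step 11.

Key step: step 8

Remark: (Z)-2-bromobut-2-ene, methyl 2-[(trimethylsilyl)oxy]prop-2-enoate and (R)-2-methylbutan-1-ol are taken as catalogue compounds.

**Step 1**
Reactants: 1 (Z)-2-bromobut-2-ene; 2 2-(iodomethyl)-4,4,5,5-tetramethyl-1,3,2-dioxaborolane
Product: 4 4,4,5,5-tetramethyl-2-[(2Z)-2-methylbut-2-en-1-yl]-1,3,2-dioxaborolane, via (E)-but-2-en-2-yllithium 3 (not isolated)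
Conditions: t-BuLi (2 equiv), THF/Et2O, −78 °C; then 2, −78 °C to rt
Reagents that add atoms: none
Why: Br/Li exchange goes with retention and the alkenyllithium undergoes Matteson homologation (boron ate complex, 1,2-shift with loss of iodide), so the olefin geometry is carried into the allylboronate.

**Step 2**
Reactants: 4; 5 3-(trimethylsilyl)prop-2-ynal
Product: 7 (3R,4S)-4,5-dimethylhex-5-en-1-yn-3-ol, via pinacol borate ester 6 (not isolated)
Conditions: (R)-TRIP (5 mol %), toluene, −30 °C; then K2CO3 (cat.), MeOH, rt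
Reagents that add atoms: none
Why: chiral phosphoric acid-catalysed allylboration through a closed chair transition state should turn the (Z)-geometry into the syn C-3/C-4 relationship, with the catalyst (hydrogen bond to the pinacol oxygen) choosing the aldehyde face for (3R) by analogy with simple aldehydes, and methanolysis then frees the hydroxyl and the alkyne C–H.

**Step 3**
Reactants: 7
Product: 8 tert-butyl{[(3R,4S)-4,5-dimethylhex-5-en-1-yn-3-yl]oxy}dimethylsilane
Conditions: TBSCl, imidazole, DMF, rt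
Reagents that add atoms: tert-butyl(chloro)dimethylsilane, CC(C)(C)[Si](C)(C)Cl
Why: standard silylation of a secondary propargylic alcohol, needed before the organolithium steps.

**Step 4**
Reactants: 8
Product: 10 (4R,5S)-4-[(tert-butyldimethylsilyl)oxy]-5,6-dimethylhept-6-en-2-ynal, via lithium acetylide 9 (not isolated)
Conditions: n-BuLi, THF, −78 °C; DMF, −78 to 0 °C; inverse quench into cold aq. KH2PO4
Reagents that add atoms: N,N-dimethylformamide, CN(C)C=O
Why: formylation of a lithium acetylide with DMF, where the acidic inverse quench releases the ynal while keeping dimethylamine protonated so that it cannot add to the triple bond.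

**Step 5**
Reactants: 10; 11 methyl 2-[(trimethylsilyl)oxy]prop-2-enoate
Product: 13 5-{(3R,4S)-3-[(tert-butyldimethylsilyl)oxy]-4,5-dimethylhex-5-en-1-yn-1-yl}-3-hydroxyfuran-2(5H)-one (both C-5 epimers), via silyl aldol adduct 12 (not isolated)
Conditions: Sc(OTf)3 (10 mol %), CH2Cl2, −78 °C; then TsOH·H2O (20 mol %), THF/H2O, rt
Reagents that add atoms: none
Why: Mukaiyama aldol addition of the pyruvate silyl enol ether to the ynal, followed by acid-catalysed lactonization and enolization to the isotetronic acid; the new carbinol centre is uncontrolled on purpose because it becomes a planar furan carbon in step 8.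

**Step 6**
Reactants: 13
Product: 14 5-{(3R,4S)-3-[(tert-butyldimethylsilyl)oxy]-4,5-dimethylhex-5-en-1-yn-1-yl}-3-methoxyfuran-2(5H)-one (both C-5 epimers)
Conditions: TMSCHN2, toluene/MeOH, 0 °C
Reagents that add atoms: (trimethylsilyl)diazomethane, C[Si](C)(C)C=[N+]=[N-]
Why: O-methylation of the acidic enol hydroxyl under neutral conditions, which avoids base-induced isomerization at the propargylic lactone carbon.

**Step 7**
Reactants: 14
Product: 15 5-{(1Z,3S,4S)-3-[(tert-butyldimethylsilyl)oxy]-4,5-dimethylhexa-1,5-dien-1-yl}-3-methoxyfuran-2(5H)-one (both C-5 epimers)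
Conditions: H2 (1 atm), Pd/CaCO3 poisoned with Pb(OAc)2, quinoline, EtOAc, rt
Reagents that add atoms: none
Why: Lindlar semi-hydrogenation adds hydrogen syn to the alkyne only, giving the cis C-1=C-2 alkene that ring B needs while the 1,1-disubstituted alkene and the butenolide alkene stay untouched.

**Step 8**
Reactants: 15
Product: 18 (4aS,7S,8S,8aS)-7-[(tert-butyldimethylsilyl)oxy]-4a-hydroxy-3-methoxy-8,8a-dimethyl-4a,7,8,8a-tetrahydronaphthalen-2(1H)-one, via silyloxyfuran 16 (not isolated), via oxanorbornene cycloadduct 17 (not isolated)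
Conditions: TMSOTf, Et3N, toluene, 0 °C; then 110 °C, BHT (cat.); then aq. citric acid, THF, 0 °C
Reagents that add atoms: none
Why: Proposed new method: Et3N/TMSOTf enolizes butenolide 15 at its γ-carbon to the aromatic 2-silyloxy-3-methoxyfuran 16, whose α-carbons C-10 and C-7 add suprafacially to the tethered alkene C-5=C-6 in a thermal [4+2] cycloaddition (intramolecular Diels–Alder reaction of a furan), after which the bridgehead silyl ketal of 17 collapses at C-7, so the dearomatization becomes irreversible and the furan oxygen ends as the C-10 hydroxyl. The closest known reaction types are the intramolecular Diels–Alder reactions of 2-amido- and 2-alkoxyfurans with unactivated tethered alkenes followed by heteroatom-assisted opening of the oxygen bridge, and the intermolecular Diels–Alder/ring-opening of 2-silyloxyfurans; what has not been shown is this combination with an all-carbon alkenyl tether on C-5 of a 2-silyloxyfuran. Ring A is closed by the cycloaddition itself (six-membered, both new bonds), and ring B is the tether ring of a type 1 intramolecular Diels–Alder reaction, six-membered and exo-fused because a four-atom tether can only span the bridgehead and the exo position on the side of the oxygen bridge. C-5 is set relative to C-3/C-4 by the half-chair of the forming ring B, in which the C-4 methyl and the C-3 silyloxy group are both pseudo-equatorial, whereas addition to the other furan face would make both pseudo-axial with 1,3-diaxial contacts to the oxygen bridge and to C-14; C-10 follows from the suprafacial addition (hydroxyl trans to the angular methyl) and is deleted in step 11. The step needs chemoselectivity for the [4+2] mode over Cope rearrangement of the 1,5-diene and over loss of the silyl group from 16, which should be secured by the very electron-rich diene, by the cis C-1=C-2 bond that holds C-5=C-6 over C-10/C-7, and by the irreversible ketal collapse that drains the adduct.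

**Step 9**
Reactants: 18; 19 2-bromoprop-2-en-1-ol
Product: 21 (2S,4aS,7S,8S,8aS)-7-[(tert-butyldimethylsilyl)oxy]-2-(3-hydroxyprop-1-en-2-yl)-3-methoxy-8,8a-dimethyl-1,7,8,8a-tetrahydronaphthalene-2,4a(2H)-diol, via lithium 2-lithioprop-2-en-1-olate 20 (not isolated)
Conditions: 19, t-BuLi (3 equiv per 19), Et2O, −78 to 0 °C; CeCl3, THF, −78 °C; then 18, −78 to −40 °C; aq. NH4Cl
Reagents that add atoms: none
Why: organocerium-mediated 1,2-addition of the alkenyl-metal to the enolizable C-7 ketone (one extra equivalent is spent on the C-10 hydroxyl) should occur by equatorial attack on the face opposite the axial C-14 methyl, which puts C-11 trans and the new hydroxyl cis to the angular methyl as in the target.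

**Step 10**
Reactants: 21
Product: 22 2-[(2S,4aS,7S,8S,8aS)-7-[(tert-butyldimethylsilyl)oxy]-2,4a-dihydroxy-3-methoxy-8,8a-dimethyl-1,2,4a,7,8,8a-hexahydronaphthalen-2-yl]prop-2-en-1-yl acetate
Conditions: Ac2O, pyridine, CH2Cl2, 0 °C
Reagents that add atoms: acetic anhydride, CC(=O)OC(C)=O
Why: acetylation under these conditions touches only the primary allylic hydroxyl, since both other hydroxyls are tertiary.

**Step 11**
Reactants: 22
Product: 23 2-[(3S,4aS,5S,6S)-3,6-dihydroxy-4a,5-dimethyl-2-oxo-2,3,4,4a,5,6-hexahydronaphthalen-3-yl]prop-2-en-1-yl acetate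
Conditions: 48% aq. HF, MeCN, 0 °C to rt
Reagents that add atoms: water, O
Why: acid ionizes the tertiary, doubly allylic C-10 hydroxyl to a methoxy-stabilized cation that is hydrated at C-8 and loses methanol (the hydroxy enol ether counterpart of the Stork–Danheiser transposition work-up), giving the C-8 ketone with C-9=C-10 in conjugation with C-1=C-2, while HF also removes the C-3 silyl ether.

**Step 12**
Reactants: 24 (R)-2-methylbutan-1-ol; 25 2-(triphenylphosphoranylidene)propanal
Product: 27 (2E,4R)-2,4-dimethylhex-2-enal, via (R)-2-methylbutanal 26 (not isolated)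
Conditions: TEMPO (10 mol %), PhI(OAc)2, CH2Cl2, rt; aq. NaHCO3 wash; then 25, CH2Cl2, 40 °C
Reagents that add atoms: none
Why: TEMPO-catalysed oxidation gives the configurationally labile aldehyde, which is used in solution at once in a Wittig reaction with the stabilized ylide that should give the (E)-trisubstituted enal.

**Step 13**
Reactants: 27; 28 ethyl (triphenylphosphoranylidene)acetate
Product: 29 ethyl (2E,4E,6R)-4,6-dimethylocta-2,4-dienoate
Conditions: toluene, 60 °C
Reagents that add atoms: none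
Why: Wittig olefination with a stabilized ylide under neutral conditions should give the (E)-enoate without touching the allylic stereocentre.

**Step 14**
Reactants: 29
Product: 30 (2E,4E,6R)-4,6-dimethylocta-2,4-dienoic acid
Conditions: LiOH·H2O, THF/H2O, rt; then 1 M HCl
Reagents that add atoms: lithium hydroxide, [Li+].[OH-]
Why: mild saponification of the ethyl ester, with no acidic hydrogen at the C-6 stereocentre to epimerize.

**Step 15**
Reactants: 23; 30
Product: 32 CNP0160850.1 (target), via mixed anhydride 31 (not isolated)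
Conditions: 30, 2,4,6-trichlorobenzoyl chloride, Et3N, THF, rt; then 23, DMAP, toluene, rt
Reagents that add atoms: none
Why: Yamaguchi esterification acylates the secondary allylic C-3 hydroxyl, while the tertiary C-7 hydroxyl next to the ketone is too hindered to react.

**Compound list**
1 | (Z)-2-bromobut-2-ene | C/C=C(\Br)C | starting material
2 | 2-(iodomethyl)-4,4,5,5-tetramethyl-1,3,2-dioxaborolane | ICB1OC(C)(C)C(C)(C)O1 | starting material
3 | (E)-but-2-en-2-yllithium (lithium where bromine was, cis to the C-4 methyl) | C/C=C(\[Li])C | intermediate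
4 | 4,4,5,5-tetramethyl-2-[(2Z)-2-methylbut-2-en-1-yl]-1,3,2-dioxaborolane | C/C=C(\CB1OC(C)(C)C(C)(C)O1)C | intermediate
5 | 3-(trimethylsilyl)prop-2-ynal | C[Si](C)(C)C#CC=O | starting material
6 | 2-{[(3R,4S)-4,5-dimethyl-1-(trimethylsilyl)hex-5-en-1-yn-3-yl]oxy}-4,4,5,5-tetramethyl-1,3,2-dioxaborolane | C[Si](C)(C)C#C[C@H](OB1OC(C)(C)C(C)(C)O1)[C@@H](C)C(C)=C | intermediate
7 | (3R,4S)-4,5-dimethylhex-5-en-1-yn-3-ol (syn) | C#C[C@H](O)[C@@H](C)C(C)=C | intermediate
8 | tert-butyl{[(3R,4S)-4,5-dimethylhex-5-en-1-yn-3-yl]oxy}dimethylsilane | C#C[C@H](O[Si](C)(C)C(C)(C)C)[C@@H](C)C(C)=C | intermediate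
9 | lithium acetylide of 8 | [Li]C#C[C@H](O[Si](C)(C)C(C)(C)C)[C@@H](C)C(C)=C | intermediate
10 | (4R,5S)-4-[(tert-butyldimethylsilyl)oxy]-5,6-dimethylhept-6-en-2-ynal | O=CC#C[C@H](O[Si](C)(C)C(C)(C)C)[C@@H](C)C(C)=C | intermediate
11 | methyl 2-[(trimethylsilyl)oxy]prop-2-enoate | C=C(O[Si](C)(C)C)C(=O)OC | starting material
12 | methyl (7R,8S)-7-[(tert-butyldimethylsilyl)oxy]-8,9-dimethyl-2-oxo-4-[(trimethylsilyl)oxy]dec-9-en-5-ynoate (both C-4 epimers) | COC(=O)C(=O)CC(O[Si](C)(C)C)C#C[C@H](O[Si](C)(C)C(C)(C)C)[C@@H](C)C(C)=C | intermediate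
13 | 5-{(3R,4S)-3-[(tert-butyldimethylsilyl)oxy]-4,5-dimethylhex-5-en-1-yn-1-yl}-3-hydroxyfuran-2(5H)-one (both C-5 epimers) | OC1=CC(C#C[C@H](O[Si](C)(C)C(C)(C)C)[C@@H](C)C(C)=C)OC1=O | intermediate
14 | 5-{(3R,4S)-3-[(tert-butyldimethylsilyl)oxy]-4,5-dimethylhex-5-en-1-yn-1-yl}-3-methoxyfuran-2(5H)-one (both C-5 epimers) | COC1=CC(C#C[C@H](O[Si](C)(C)C(C)(C)C)[C@@H](C)C(C)=C)OC1=O | intermediate
15 | 5-{(1Z,3S,4S)-3-[(tert-butyldimethylsilyl)oxy]-4,5-dimethylhexa-1,5-dien-1-yl}-3-methoxyfuran-2(5H)-one (both C-5 epimers) | COC1=CC(/C=C\[C@H](O[Si](C)(C)C(C)(C)C)[C@@H](C)C(C)=C)OC1=O | intermediate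
16 | tert-butyl({(1Z,3S,4S)-1-[4-methoxy-5-(trimethylsilyloxy)furan-2-yl]-4,5-dimethylhexa-1,5-dien-3-yl}oxy)dimethylsilane | COc1cc(/C=C\[C@H](O[Si](C)(C)C(C)(C)C)[C@@H](C)C(C)=C)oc1O[Si](C)(C)C | intermediate
17 | oxanorbornene cycloadduct: oxygen bridge from C-7 to C-10 on the face of C-4, trimethylsilyloxy on C-7, methoxy on C-8, C-8=C-9 and C-1=C-2 double bonds, silyloxy on C-3, methyls on C-4 and C-5 | COC1=C[C@@]23C=C[C@H](O[Si](C)(C)C(C)(C)C)[C@@H](C)[C@]2(C)C[C@]1(O[Si](C)(C)C)O3 | intermediate
18 | (4aS,7S,8S,8aS)-7-[(tert-butyldimethylsilyl)oxy]-4a-hydroxy-3-methoxy-8,8a-dimethyl-4a,7,8,8a-tetrahydronaphthalen-2(1H)-one (C-7 ketone, C-8 methyl enol ether, C-10 hydroxyl trans to C-14) | COC1=C[C@@]2(O)C=C[C@H](O[Si](C)(C)C(C)(C)C)[C@@H](C)[C@]2(C)CC1=O | intermediate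
19 | 2-bromoprop-2-en-1-ol | OCC(Br)=C | starting material
20 | lithium 2-lithioprop-2-en-1-olate | [Li]OCC([Li])=C | intermediate
21 | (2S,4aS,7S,8S,8aS)-7-[(tert-butyldimethylsilyl)oxy]-2-(3-hydroxyprop-1-en-2-yl)-3-methoxy-8,8a-dimethyl-1,7,8,8a-tetrahydronaphthalene-2,4a(2H)-diol | COC1=C[C@@]2(O)C=C[C@H](O[Si](C)(C)C(C)(C)C)[C@@H](C)[C@]2(C)C[C@]1(O)C(=C)CO | intermediate
22 | 2-[(2S,4aS,7S,8S,8aS)-7-[(tert-butyldimethylsilyl)oxy]-2,4a-dihydroxy-3-methoxy-8,8a-dimethyl-1,2,4a,7,8,8a-hexahydronaphthalen-2-yl]prop-2-en-1-yl acetate | COC1=C[C@@]2(O)C=C[C@H](O[Si](C)(C)C(C)(C)C)[C@@H](C)[C@]2(C)C[C@]1(O)C(=C)COC(C)=O | intermediate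
23 | 2-[(3S,4aS,5S,6S)-3,6-dihydroxy-4a,5-dimethyl-2-oxo-2,3,4,4a,5,6-hexahydronaphthalen-3-yl]prop-2-en-1-yl acetate | O=C1C=C2C=C[C@H](O)[C@@H](C)[C@]2(C)C[C@]1(O)C(=C)COC(C)=O | intermediate
24 | (R)-2-methylbutan-1-ol | OC[C@H](C)CC | starting material
25 | 2-(triphenylphosphoranylidene)propanal | CC(C=O)=P(c1ccccc1)(c1ccccc1)c1ccccc1 | starting material
26 | (R)-2-methylbutanal | O=C[C@H](C)CC | intermediate
27 | (2E,4R)-2,4-dimethylhex-2-enal | O=C/C(C)=C/[C@H](C)CC | intermediate
28 | ethyl (triphenylphosphoranylidene)acetate | CCOC(=O)C=P(c1ccccc1)(c1ccccc1)c1ccccc1 | starting material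
29 | ethyl (2E,4E,6R)-4,6-dimethylocta-2,4-dienoate | CCOC(=O)/C=C/C(C)=C/[C@H](C)CC | intermediate
30 | (2E,4E,6R)-4,6-dimethylocta-2,4-dienoic acid | OC(=O)/C=C/C(C)=C/[C@H](C)CC | intermediate
31 | (2E,4E,6R)-4,6-dimethylocta-2,4-dienoic 2,4,6-trichlorobenzoic anhydride | O=C(OC(=O)c1c(Cl)cc(Cl)cc1Cl)/C=C/C(C)=C/[C@H](C)CC | intermediate
32 | (3S,4aS,5S,6S)-3-[3-(acetyloxy)prop-1-en-2-yl]-3-hydroxy-4a,5-dimethyl-2-oxo-2,3,4,4a,5,6-hexahydronaphthalen-6-yl (2E,4E,6R)-4,6-dimethylocta-2,4-dienoate (CNP0160850.1) | C=C(COC(C)=O)[C@@]1(O)C[C@]2(C)C(=CC1=O)C=C[C@H](OC(=O)/C=C/C(C)=C/[C@H](C)CC)[C@H]2C | target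

**Totals**
Total step count: 15. Longest linear sequence: 12 (steps 1 to 11 and step 15); steps 12 to 14 make the side-chain acid.

**Steps most likely to fail**

Step 8 (proposed new method). The cycloaddition onto the unactivated, 1,1-disubstituted alkene may be slower than loss of the silyl group from the silyloxyfuran or Cope rearrangement of the 1,5-diene, so that ring closure never competes. The fallback sets out from 8 and returns at 18, replacing the furan by a 2-pyranone whose cycloaddition is made irreversible by loss of CO2. Sonogashira coupling of 8 with 6-chloro-4-methoxy-2H-pyran-2-one (Pd(PPh3)2Cl2, CuI, Et3N) would give 6-alkynyl-4-methoxypyranone F1. Lindlar semi-hydrogenation would give the (Z)-alkenylpyranone F2. Thermolysis (o-dichlorobenzene, 180 °C) would bring about the intramolecular Diels–Alder reaction of the pyranone with C-5=C-6 and extrusion of CO2 to the ring A dienol ether F3. Singlet oxygen (O2, light, tetraphenylporphyrin) should add across C-7/C-10 on the face away from the angular methyl to give endoperoxide F4, and Et3N (Kornblum–DeLaMare rearrangement) would then give 18.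

Step 9. The ketone may be enolized toward C-6, or the doubly metallated reagent may add too slowly, so that starting ketone returns; facial selectivity may also erode. The fallback sets out from 18 and returns at 23, adding a simple isopropenyl group and oxidizing its methyl afterwards. Isopropenylmagnesium bromide with CeCl3 would give the isopropenyl carbinol F5. PPTS in wet acetone would collapse the hydroxy enol ether to the dienone with the silyl ether kept, F6. Ene-type allylic chlorination of the 1,1-disubstituted alkene (Ca(OCl)2, solid CO2, CH2Cl2/H2O, 0 °C) would give allylic chloride F7. CsOAc in DMF would give allylic acetate F8, and HF in MeCN would remove the silyl ether to give 23.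

Step 2. Face discrimination on the small ynal may be poor, or the boronate may isomerize from Z to E, so that enantiomeric or syn/anti purity is lost. The fallback sets out from 5 and returns at 8, taking the syn relationship from an auxiliary-controlled aldol reaction. The boron enolate of (R)-4-benzyl-3-propanoyl-1,3-oxazolidin-2-one (Bu2BOTf, iPr2NEt) and 5 would give the Evans syn-aldol adduct F9. AlMe3 with N,O-dimethylhydroxylamine hydrochloride would give Weinreb amide F10. TBSOTf and 2,6-lutidine would give silyl ether F11. MeMgBr would give methyl ketone F12. Methylenetriphenylphosphorane would give the silylalkyne F13, and K2CO3 in MeOH would give 8.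

**Further compounds**
F1 | step 8 | 6-{(3R,4S)-3-[(tert-butyldimethylsilyl)oxy]-4,5-dimethylhex-5-en-1-yn-1-yl}-4-methoxy-2H-pyran-2-one | COc1cc(C#C[C@H](O[Si](C)(C)C(C)(C)C)[C@@H](C)C(C)=C)oc(=O)c1
F2 | step 8 | 6-{(1Z,3S,4S)-3-[(tert-butyldimethylsilyl)oxy]-4,5-dimethylhexa-1,5-dien-1-yl}-4-methoxy-2H-pyran-2-one | COc1cc(/C=C\[C@H](O[Si](C)(C)C(C)(C)C)[C@@H](C)C(C)=C)oc(=O)c1
F3 | step 8 | ring A dienol ether: C-7=C-8(OMe)–C-9=C-10 and C-1=C-2 double bonds, silyloxy on C-3, cis methyls on C-4 and C-5 | COC1=CC[C@@]2(C)[C@H](C)[C@@H](O[Si](C)(C)C(C)(C)C)C=CC2=C1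
F4 | step 8 | endoperoxide of F3: O–O bridge from C-7 to C-10 on the face opposite C-14 | COC1=C[C@@]23C=C[C@H](O[Si](C)(C)C(C)(C)C)[C@@H](C)[C@]2(C)C[C@@H]1OO3
F5 | step 9 | (2S,4aS,7S,8S,8aS)-7-[(tert-butyldimethylsilyl)oxy]-3-methoxy-8,8a-dimethyl-2-(prop-1-en-2-yl)-1,7,8,8a-tetrahydronaphthalene-2,4a(2H)-diol | COC1=C[C@@]2(O)C=C[C@H](O[Si](C)(C)C(C)(C)C)[C@@H](C)[C@]2(C)C[C@]1(O)C(C)=C
F6 | step 9 | (3S,4aS,5S,6S)-6-[(tert-butyldimethylsilyl)oxy]-3-hydroxy-4a,5-dimethyl-3-(prop-1-en-2-yl)-4,4a,5,6-tetrahydronaphthalen-2(3H)-one | O=C1C=C2C=C[C@H](O[Si](C)(C)C(C)(C)C)[C@@H](C)[C@]2(C)C[C@]1(O)C(C)=C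
F7 | step 9 | (3S,4aS,5S,6S)-6-[(tert-butyldimethylsilyl)oxy]-3-(3-chloroprop-1-en-2-yl)-3-hydroxy-4a,5-dimethyl-4,4a,5,6-tetrahydronaphthalen-2(3H)-one | O=C1C=C2C=C[C@H](O[Si](C)(C)C(C)(C)C)[C@@H](C)[C@]2(C)C[C@]1(O)C(=C)CCl
F8 | step 9 | 2-[(3S,4aS,5S,6S)-6-[(tert-butyldimethylsilyl)oxy]-3-hydroxy-4a,5-dimethyl-2-oxo-2,3,4,4a,5,6-hexahydronaphthalen-3-yl]prop-2-en-1-yl acetate | O=C1C=C2C=C[C@H](O[Si](C)(C)C(C)(C)C)[C@@H](C)[C@]2(C)C[C@]1(O)C(=C)COC(C)=O
F9 | step 2 | (4R)-4-benzyl-3-[(2R,3R)-3-hydroxy-2-methyl-5-(trimethylsilyl)pent-4-ynoyl]-1,3-oxazolidin-2-one | C[Si](C)(C)C#C[C@H](O)[C@@H](C)C(=O)N1C(=O)OC[C@H]1Cc1ccccc1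
F10 | step 2 | (2R,3R)-3-hydroxy-N-methoxy-N,2-dimethyl-5-(trimethylsilyl)pent-4-ynamide | C[Si](C)(C)C#C[C@H](O)[C@@H](C)C(=O)N(C)OC
F11 | step 2 | (2R,3R)-3-[(tert-butyldimethylsilyl)oxy]-N-methoxy-N,2-dimethyl-5-(trimethylsilyl)pent-4-ynamide | C[Si](C)(C)C#C[C@H](O[Si](C)(C)C(C)(C)C)[C@@H](C)C(=O)N(C)OC
F12 | step 2 | (3R,4R)-4-[(tert-butyldimethylsilyl)oxy]-3-methyl-6-(trimethylsilyl)hex-5-yn-2-one | C[Si](C)(C)C#C[C@H](O[Si](C)(C)C(C)(C)C)[C@@H](C)C(C)=O
F13 | step 2 | tert-butyl{[(3R,4S)-4,5-dimethyl-1-(trimethylsilyl)hex-5-en-1-yn-3-yl]oxy}dimethylsilane | C[Si](C)(C)C#C[C@H](O[Si](C)(C)C(C)(C)C)[C@@H](C)C(C)=C
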